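**Plan**

1. Retrosynthetic cuts, in order: (a) the two C–C bonds from the lactone α- and β-carbons to the bicyclo[2.2.2]octene bridgeheads (retro-Diels–Alder to (+)-altholactone 16 and (R)-α-phellandrene 17); (b) the lactone C=C (metathesis) and acyl–O bond; (c) the ring-fusion C–C bond shared by the tetrahydrofuran and the δ-lactone; (d) the benzylic C–O bond (epoxide opening of phenylglycidol by allyl alcohol).
2. Enabling feature: both fusion methines are oxygenated. One carries the ring ether oxygen and the lactone's alkene carbon, the other the lactone oxygen. This cis-1,2-diol monoether beside a vinyl-type carbon is the retron of a (Z)-γ-alkoxyallylboronate adding to an aldehyde. The acetal-level carbon acts as donor (polarity reversal), and the target's own O–CH(Ph)–CH(O) chain is the tether, so the addition closes the tetrahydrofuran.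
3. Forward order: epoxide opening, silylation, allyl ether lithiation/borylation, one-flask oxidation/intramolecular allylboration (tetrahydrofuran), acrylate formation and ring-closing metathesis (δ-lactone), desilylation, Diels–Alder (bicyclooctene).
4. Stereochemistry: CH(Ph) and CH(OH) come from the epoxide (inversion at the benzylic carbon). Both fusion centres come from the (Z)-enol ether in a chair transition state biased by the OTES centre. The four cycloaddition centres come from endo, convex-face, anti-to-isopropyl addition; the isopropyl centre comes from 17.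

Key step: step 4

Remark: (2S,3S)-3-phenylglycidol (also one Sharpless asymmetric epoxidation from cinnamyl alcohol) and (R)-(−)-α-phellandrene are taken as commercial, enantiomerically enriched materials.

**Route**

Step 1
Reactants: 1 (2S,3S)-3-phenylglycidol; 2 allyl alcohol
Product: 3 (2S,3R)-3-(allyloxy)-3-phenylpropane-1,2-diol
Conditions: allyl alcohol (10 equiv), Ti(OiPr)4 (1.5 equiv), CH2Cl2, rt to 40 °C; aq tartaric acid work-up
Reagents that add atoms: allyl alcohol (2), C=CCO
Why: Ti(OiPr)4-mediated opening of a 2,3-epoxy alcohol by an alcohol nucleophile: the titanium-bound glycidol is attacked at the activated benzylic C3 in an SN2 sense (inversion), so the trans-(2S,3S)-epoxide should give the erythro (2S,3R) ether-diol with C2 untouched.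

Step 2
Reactants: 3 (2S,3R)-3-(allyloxy)-3-phenylpropane-1,2-diol; 4 chlorotriethylsilane
Product: 5 (2S,3R)-3-(allyloxy)-3-phenyl-1,2-bis(triethylsilyloxy)propane
Conditions: Et3SiCl (2.4 equiv), imidazole, DMAP (cat.), CH2Cl2, 0 °C to rt
Reagents that add atoms: chlorotriethylsilane (4), CC[Si](Cl)(CC)CC
Why: Standard silyl ether formation masks both hydroxyls for the lithiation and provides a primary TES ether that can later be oxidised directly; no stereocentre is touched.

Step 3
Reactants: 5 (2S,3R)-3-(allyloxy)-3-phenyl-1,2-bis(triethylsilyloxy)propane; 6 2-isopropoxy-4,4,5,5-tetramethyl-1,3,2-dioxaborolane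
Product: 9 2-[(Z)-3-{[(1R,2S)-1-phenyl-2,3-bis(triethylsilyloxy)propyl]oxy}prop-2-en-1-yl]-4,4,5,5-tetramethyl-1,3,2-dioxaborolane, via allyllithium 7 (not isolated), via borate complex 8 (not isolated)
Conditions: s-BuLi (1.2 equiv), THF, −78 °C, 30 min; then 6, −78 to −40 °C; pH 7 buffer
Reagents that add atoms: 2-isopropoxy-4,4,5,5-tetramethyl-1,3,2-dioxaborolane (6), CC(C)OB1OC(C)(C)C(C)(C)O1
Why: α-Lithiation of an allyl ether followed by borate trapping (the standard preparation of (Z)-γ-alkoxyallylboronates): s-BuLi removes the allylic proton next to oxygen, the oxygen-chelated oxyallyl anion is held in the Z form, the borate is attacked through the γ-terminus and complex 8 loses isopropoxide, so the enol ether geometry that later decides the cis ring fusion is set here.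

Step 4
Reactants: 9 (Z)-γ-alkoxyallyl pinacol boronate from step 3
Product: 12 (2S,3R,4S,5R)-5-phenyl-4-(triethylsilyloxy)-2-vinyltetrahydrofuran-3-ol, via aldehyde 10 (not isolated), via boryl ether 11 (not isolated)
Conditions: (COCl)2 (4 equiv), DMSO (8 equiv), CH2Cl2, −78 to −40 °C; Et3N, −78 °C to rt; aq NaHCO3
Reagents that add atoms: none
Why: The activated sulfoxide cleaves and oxidises only the unhindered primary TES ether to aldehyde 10 (Swern oxidation of a primary silyl ether), and on warming the aldehyde carbon is attacked by the oxygen-bearing γ-carbon of the tethered allylboronate through a closed chair-like six-membered B–O=C···C=C–C transition state, boron passing to the carbonyl oxygen and the double bond shifting to the terminal vinyl position. The closest known reaction type is the intramolecular allylboration of ω-oxo allylboronates to 2-vinylcycloalkanols and 2-vinyl-3-hydroxy cyclic ethers, together with the intermolecular addition of (Z)-γ-alkoxyallylboronates to aldehydes that gives syn-1,2-diol monoethers. The tetrahydrofuran is closed in the 5-exo-trig mode with respect to the carbonyl, and the O–CH(Ph)–CH(OTES) tether is part of the target. The new carbinol carbon and the new ether carbon are set cis to each other by the (Z)-enol ether, which places the ether oxygen axial and the aldehyde chain equatorial on the chair, the only pairing the three-atom tether can span. Their absolute sense is set by the existing OTES-bearing carbon: the chair with the carbonyl oxygen anti to the adjacent C–OTES bond (opposed dipoles, silyloxy group away from the dioxaborolane) should be preferred and, given the erythro backbone, it places the vinyl group cis to phenyl. The step needs chemoselection between the two TES ethers and survival of the enol ether, which rest on the steric difference at −40 °C and on adding the amine before warming.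

Step 5
Reactants: 12 (2S,3R,4S,5R)-5-phenyl-4-(triethylsilyloxy)-2-vinyltetrahydrofuran-3-ol; 13 acryloyl chloride
Product: 14 (2S,3R,4R,5R)-5-phenyl-4-(triethylsilyloxy)-2-vinyltetrahydrofuran-3-yl acrylate
Conditions: acryloyl chloride, i-Pr2NEt, DMAP (cat.), CH2Cl2, −20 to 0 °C
Reagents that add atoms: acryloyl chloride (13), C=CC(=O)Cl
Why: DMAP-catalysed O-acylation of the secondary alcohol with an acid chloride installs the second alkene for metathesis without touching any stereocentre.

Step 6
Reactants: 14 acrylate from step 5
Product: 15 (2R,3R,3aR,7aS)-2-phenyl-3-(triethylsilyloxy)-2,3,3a,7a-tetrahydro-5H-furo[3,2-b]pyran-5-one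
Conditions: second-generation Grubbs catalyst RuCl2(=CHPh)(H2IMes)(PCy3) (5 mol %), CH2Cl2 (5 mM), 40 °C
Reagents that add atoms: none
Why: Ring-closing metathesis of an acrylate with a vicinal cis vinyl group should give the 5,6-dihydro-2H-pyran-2-one with loss of ethene, the ring alkene geometry and the cis fusion being dictated by the six-membered ring and the centres already present.

Step 7
Reactants: 15 O-TES-altholactone
Product: 16 (+)-altholactone, (2R,3R,3aS,7aS)-3-hydroxy-2-phenyl-2,3,3a,7a-tetrahydro-5H-furo[3,2-b]pyran-5-one
Conditions: HF·pyridine, pyridine, THF, 0 °C to rt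
Reagents that add atoms: none
Why: Buffered fluoride cleavage of the secondary TES ether (silyl ether deprotection) leaves the unsaturated lactone untouched and should give the free alcohol.

Step 8
Reactants: 16 (+)-altholactone; 17 (R)-(−)-α-phellandrene
Product: 18 target, the endo Diels–Alder adduct of 16 and 17
Conditions: 17 (10 equiv), BHT (cat.), toluene, sealed tube, 120 °C
Reagents that add atoms: (R)-α-phellandrene (17), CC1=CC[C@H](C(C)C)C=C1
Why: Biomimetic intermolecular Diels–Alder reaction: the enoate C=C should add suprafacially (cis lactone/bicycle fusion) with the lactone carbonyl endo (Alder rule), on the convex face of the cis-fused furopyranone anti to the tetrahydrofuran ring and its phenyl group, on the diene face anti to the isopropyl group (which ends syn to the new alkene), and with the lactone β-carbon bonding to the diene terminus next to the methyl-bearing carbon (largest HOMO coefficient, "para" orientation), the isopropyl stereocentre being carried over from 17.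

**Compound list**

1 | (2S,3S)-3-phenylglycidol, trans-(3-phenyloxiran-2-yl)methanol | OC[C@@H]1O[C@H]1c2ccccc2 | starting material
2 | allyl alcohol | C=CCO | starting material
3 | (2S,3R)-3-(allyloxy)-3-phenylpropane-1,2-diol (erythro) | OC[C@H](O)[C@@H](c1ccccc1)OCC=C | intermediate
4 | chlorotriethylsilane | CC[Si](Cl)(CC)CC | starting material
5 | (2S,3R)-3-(allyloxy)-3-phenyl-1,2-bis(triethylsilyloxy)propane | CC[Si](CC)(CC)OC[C@H](O[Si](CC)(CC)CC)[C@@H](c1ccccc1)OCC=C | intermediate
6 | 2-isopropoxy-4,4,5,5-tetramethyl-1,3,2-dioxaborolane | CC(C)OB1OC(C)(C)C(C)(C)O1 | starting material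
7 | α-lithiated allyl ether of 5 (1-alkoxyallyllithium) | CC[Si](CC)(CC)OC[C@H](O[Si](CC)(CC)CC)[C@@H](c1ccccc1)OC([Li])C=C | intermediate
8 | lithium isopropoxy(pinacolato)borate complex of the (Z)-γ-alkoxyallyl unit | CC[Si](CC)(CC)OC[C@H](O[Si](CC)(CC)CC)[C@@H](c1ccccc1)O/C=C\C[B-]1(OC(C)C)OC(C)(C)C(C)(C)O1.[Li+] | intermediate
9 | 2-[(Z)-3-{[(1R,2S)-1-phenyl-2,3-bis(triethylsilyloxy)propyl]oxy}prop-2-en-1-yl]-4,4,5,5-tetramethyl-1,3,2-dioxaborolane | CC[Si](CC)(CC)OC[C@H](O[Si](CC)(CC)CC)[C@@H](c1ccccc1)O/C=C\CB1OC(C)(C)C(C)(C)O1 | intermediate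
10 | (2R,3R)-3-phenyl-3-{[(Z)-3-(pinacolboryl)prop-1-en-1-yl]oxy}-2-(triethylsilyloxy)propanal | O=C[C@H](O[Si](CC)(CC)CC)[C@@H](c1ccccc1)O/C=C\CB1OC(C)(C)C(C)(C)O1 | intermediate
11 | O-pinacolboryl ether of 12 | CC1(C)OB(O[C@H]2[C@H](O[Si](CC)(CC)CC)[C@@H](c3ccccc3)O[C@H]2C=C)OC1(C)C | intermediate
12 | (2S,3R,4S,5R)-5-phenyl-4-(triethylsilyloxy)-2-vinyltetrahydrofuran-3-ol (vinyl, OH and phenyl cis; OTES trans) | O[C@H]1[C@H](O[Si](CC)(CC)CC)[C@@H](c2ccccc2)O[C@H]1C=C | intermediate
13 | acryloyl chloride | C=CC(=O)Cl | starting material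
14 | (2S,3R,4R,5R)-5-phenyl-4-(triethylsilyloxy)-2-vinyltetrahydrofuran-3-yl acrylate | C=CC(=O)O[C@H]1[C@H](O[Si](CC)(CC)CC)[C@@H](c2ccccc2)O[C@H]1C=C | intermediate
15 | (2R,3R,3aR,7aS)-2-phenyl-3-(triethylsilyloxy)-2,3,3a,7a-tetrahydro-5H-furo[3,2-b]pyran-5-one (O-TES-altholactone) | O1[C@H]2[C@H](O[Si](CC)(CC)CC)[C@@H](c3ccccc3)O[C@H]2C=CC1=O | intermediate
16 | (+)-altholactone, (2R,3R,3aS,7aS)-3-hydroxy-2-phenyl-2,3,3a,7a-tetrahydro-5H-furo[3,2-b]pyran-5-one | O1[C@H]2[C@H](O)[C@@H](c3ccccc3)O[C@H]2C=CC1=O | intermediate
17 | (R)-(−)-α-phellandrene, (5R)-5-isopropyl-2-methylcyclohexa-1,3-diene | CC1=CC[C@H](C(C)C)C=C1 | starting material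
18 | target: δ-lactone cis-fused to 5-methyl-8-isopropylbicyclo[2.2.2]oct-5-ene (carbonyl carbon on the bridgehead next to CH–iPr, lactone endo, isopropyl syn to the C=C bridge), altholactone tetrahydrofuran on the opposite lactone face | CC1=C[C@@H]2[C@@H]3C(=O)O[C@H]4[C@H](O)[C@@H](c5ccccc5)O[C@H]4[C@@H]3[C@H]1C[C@@H]2C(C)C | target

**Step count and risks**

Total steps: 8. Longest linear sequence: 8 steps (1 to 18).

Steps most likely to fail:

1. Step 4. The electron-rich (Z)-enol ether/allylboronate may be destroyed by the electrophilic chlorosulfonium species or by adventitious HCl during the warm-up needed to cleave the primary TES ether, before the aldehyde forms. Fallback, setting out from 5 and returning at 12: lithiated 5 (s-BuLi, THF, −78 °C) is trapped with Bu3SnCl instead of the borate to give the (Z)-γ-alkoxyallylstannane F1, a reagent class known to tolerate activated-DMSO oxidations. Selective Swern oxidation of its primary TES ether gives the isolable aldehyde F2. This is cyclised in a separate operation by heating in toluene (about 100 °C) through the same closed six-membered transition state (thermal allylstannane–aldehyde addition) to the tributylstannyl ether F3. Aqueous work-up then releases alcohol 12.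

2. Step 3. The benzylic proton may be removed in competition with the allylic one (leading to Wittig rearrangement or loss of silanolate), or boron may be captured at the α- rather than the γ-terminus. Fallback, setting out from 5 and returning at 10: cross-metathesis of allyl ether 5 with vinylboronic acid pinacol ester (second-generation Grubbs catalyst RuCl2(=CHPh)(H2IMes)(PCy3), CH2Cl2, 40 °C) gives the (E)-alkenylboronate F4 without any carbanion chemistry. Selective Swern oxidation of the primary TES ether gives aldehyde F5; the alkenylboronate is inert to the oxidant. A nickel hydride catalyst generated from NiCl2(dppp), Ph2PH, Zn and ZnI2 (CH2Cl2, rt) then moves the double bond by one position. This Z-selective transposition of alkenylboronates to allylboronates is known to run in the presence of aldehydes. It produces the (Z)-γ-alkoxyallylboronate aldehyde 10 in the flask, from where the main route continues through 11 to 12.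

3. Step 8. The cycloaddition of the weakly activated dihydropyranone may be slower than thermal dimerisation and hydrogen-shift isomerisation of the diene, and endo/regio control may erode at the temperature required. Fallback, setting out from 12 and returning at 18: alcohol 12 is esterified with (phenylsulfonyl)acetic acid (DCC, DMAP) to give the (phenylsulfonyl)acetate F6. Ozonolysis of the vinyl group (O3, CH2Cl2, −78 °C; Me2S) gives aldehyde F7. Intramolecular Knoevenagel condensation (piperidinium acetate) closes the 3-(phenylsulfonyl)dihydropyranone F8, a doubly activated dienophile that should add 17 at or below room temperature with the lactone carbonyl endo to give the sulfone adduct F9. Reductive desulfonylation (Al/Hg, aqueous THF), with protonation of the lactone enolate on the only accessible cis-fusion face, gives the TES ether of the target F10. HF·pyridine then gives 18.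

**Further compounds**

F1 | step 4 | (Z)-γ-alkoxyallylstannane, tributyl[(Z)-3-{[(1R,2S)-1-phenyl-2,3-bis(triethylsilyloxy)propyl]oxy}prop-2-en-1-yl]stannane | CC[Si](CC)(CC)OC[C@H](O[Si](CC)(CC)CC)[C@@H](c1ccccc1)O/C=C\C[Sn](CCCC)(CCCC)CCCC
F2 | step 4 | (2R,3R)-3-phenyl-3-{[(Z)-3-(tributylstannyl)prop-1-en-1-yl]oxy}-2-(triethylsilyloxy)propanal | O=C[C@H](O[Si](CC)(CC)CC)[C@@H](c1ccccc1)O/C=C\C[Sn](CCCC)(CCCC)CCCC
F3 | step 4 | tributylstannyl ether of 12 | CCCC[Sn](CCCC)(CCCC)O[C@H]1[C@H](O[Si](CC)(CC)CC)[C@@H](c2ccccc2)O[C@H]1C=C
F4 | step 3 | (E)-alkenylboronate, 2-[(E)-3-{[(1R,2S)-1-phenyl-2,3-bis(triethylsilyloxy)propyl]oxy}prop-1-en-1-yl]-4,4,5,5-tetramethyl-1,3,2-dioxaborolane | CC[Si](CC)(CC)OC[C@H](O[Si](CC)(CC)CC)[C@@H](c1ccccc1)OC/C=C/B1OC(C)(C)C(C)(C)O1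
F5 | step 3 | (2R,3R)-3-phenyl-3-{[(E)-3-(pinacolboryl)prop-2-en-1-yl]oxy}-2-(triethylsilyloxy)propanal | O=C[C@H](O[Si](CC)(CC)CC)[C@@H](c1ccccc1)OC/C=C/B1OC(C)(C)C(C)(C)O1
F6 | step 8 | (phenylsulfonyl)acetate of 12 | O=C(CS(=O)(=O)c1ccccc1)O[C@H]2[C@H](O[Si](CC)(CC)CC)[C@@H](c3ccccc3)O[C@H]2C=C
F7 | step 8 | 2-formyltetrahydrofuran-3-yl (phenylsulfonyl)acetate from ozonolysis of F6 | O=C(CS(=O)(=O)c1ccccc1)O[C@H]2[C@H](O[Si](CC)(CC)CC)[C@@H](c3ccccc3)O[C@H]2C=O
F8 | step 8 | 6-(phenylsulfonyl) derivative of 15 (3-sulfonyl-5,6-dihydropyran-2-one) | O1[C@H]2[C@H](O[Si](CC)(CC)CC)[C@@H](c3ccccc3)O[C@H]2C=C(S(=O)(=O)c4ccccc4)C1=O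
F9 | step 8 | Diels–Alder adduct of F8 and 17 with phenylsulfonyl on the lactone α-carbon | CC1=C[C@@H]2[C@]3(S(=O)(=O)c6ccccc6)C(=O)O[C@H]4[C@H](O[Si](CC)(CC)CC)[C@@H](c5ccccc5)O[C@H]4[C@@H]3[C@H]1C[C@@H]2C(C)C
F10 | step 8 | O-triethylsilyl ether of 18 | CC1=C[C@@H]2[C@@H]3C(=O)O[C@H]4[C@H](O[Si](CC)(CC)CC)[C@@H](c5ccccc5)O[C@H]4[C@@H]3[C@H]1C[C@@H]2C(C)C
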